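The C5 oxygen is added last. Ring A of a 6,7,8-trimethoxyflavone has a single C–H bond, at C5, and it sits peri to the C4 carbonyl oxygen of ring C; a ruthenium catalyst held by that oxygen can reach no other bond. One carbonyl-directed C–H oxygenation therefore completes the ring A oxygenation pattern without forming any ring or skeletal bond. Its substrate, 4'-pivaloyloxy-3',5',6,7,8-pentamethoxyflavone, is assembled from an ortho-hydroxyacetophenone and a syringoyl chloride that already carries the pivalate. The ester that shields ring B during the oxidation is thus present from the outset and afterwards tells O4' apart from the new 5-hydroxyl.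

Key step: step 7

Remark: diketone 11 is drawn as its diketo tautomer; it should exist largely as the hydrogen-bonded enol, which does not change the chemistry.

Step 1
Reactants: 1 2,3,4-trimethoxybenzaldehyde
Product: 3 2,3,4-trimethoxyphenol, via 2,3,4-trimethoxyphenyl formate 2 (not isolated)
Conditions: 30% H2O2, H2SO4 (cat.), MeOH, rt
Reagents that add atoms: hydrogen peroxide, OO
Why: In this Dakin-type (acid-catalysed Baeyer–Villiger) oxidation the electron-rich aryl group should migrate to oxygen in the peroxide adduct of the aldehyde, and the formate that results is methanolysed in the same flask.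

Step 2
Reactants: 3 2,3,4-trimethoxyphenol
Product: 5 2'-hydroxy-3',4',5'-trimethoxyacetophenone, via difluoroboron chelate of the ketone 4 (not isolated)
Conditions: AcOH, BF3·OEt2, 90 °C; then H2O, warm
Reagents that add atoms: acetic acid, CC(=O)O
Why: This boron trifluoride-promoted Friedel–Crafts C-acylation of a phenol (Fries-type) should go to C6, the only free position ortho to the hydroxyl and para to the C3 methoxy group, and the difluoroboron chelate protects the product from further reaction until it is hydrolysed on work-up.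

Step 3
Reactants: 6 syringic acid (4-hydroxy-3,5-dimethoxybenzoic acid); 7 pivaloyl chloride
Product: 9 3,5-dimethoxy-4-(pivaloyloxy)benzoic acid, via mixed pivalic anhydride 8 (not isolated)
Conditions: 7 (2.5 equiv), pyridine, DMAP (cat.), CH2Cl2, 0 °C → rt; then H2O/THF, rt; dilute HCl work-up
Reagents that add atoms: water, O
Why: DMAP-catalysed O-acylation should esterify the phenol while the carboxyl group is tied up as a mixed anhydride, which water cleaves again under conditions that leave the hindered aryl pivalate untouched.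

Step 4
Reactants: 9 3,5-dimethoxy-4-(pivaloyloxy)benzoic acid
Product: 10 3,5-dimethoxy-4-(pivaloyloxy)benzoyl chloride
Conditions: (COCl)2, DMF (cat.), CH2Cl2, 0 °C → rt; evaporate, use crude
Reagents that add atoms: oxalyl chloride, O=C(Cl)C(=O)Cl
Why: Acid chloride formation through the chloroiminium (Vilsmeier-type) catalyst is neutral enough that the aryl pivalate and the methyl ethers should stay intact.

Step 5
Reactants: 5 2'-hydroxy-3',4',5'-trimethoxyacetophenone; 10 3,5-dimethoxy-4-(pivaloyloxy)benzoyl chloride
Product: 11 1-(2-hydroxy-3,4,5-trimethoxyphenyl)-3-[3,5-dimethoxy-4-(pivaloyloxy)phenyl]propane-1,3-dione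
Conditions: 5, LiN(SiMe3)2 (3.2 equiv), THF, −78 → −10 °C; then 10, THF, −78 °C → rt; aq. HCl
Reagents that add atoms: none
Why: This Claisen-type C-acylation of the phenoxide–enolate dianion of an ortho-hydroxyacetophenone by an aroyl chloride (the one-flask counterpart of the Baker–Venkataraman sequence) should be driven by deprotonation of the 1,3-diketone, and the non-nucleophilic amide should spare the hindered pivalate at low temperature.

Step 6
Reactants: 11 1-(2-hydroxy-3,4,5-trimethoxyphenyl)-3-[3,5-dimethoxy-4-(pivaloyloxy)phenyl]propane-1,3-dione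
Product: 12 4'-pivaloyloxy-3',5',6,7,8-pentamethoxyflavone
Conditions: TsOH·H2O (cat.), toluene, reflux, Dean–Stark
Reagents that add atoms: none
Why: In this acid-catalysed cyclodehydration the phenol adds to the enolised aroyl carbonyl and water is lost to give the pyranone ring, and an anhydrous, non-nucleophilic acid should not cleave the aryl pivalate.

Step 7
Reactants: 12 4'-pivaloyloxy-3',5',6,7,8-pentamethoxyflavone
Product: 14 5-hydroxy-4'-pivaloyloxy-3',5',6,7,8-pentamethoxyflavone, via C5 trifluoroacetate 13 (not isolated)
Conditions: [RuCl2(p-cymene)]2 (5 mol%), PhI(OCOCF3)2 (2 equiv), TFA/TFAA, 80 °C; then aq. Na2S2O3, aq. NaHCO3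
Reagents that add atoms: [bis(trifluoroacetoxy)iodo]benzene, O=C(OI(OC(=O)C(F)(F)F)c1ccccc1)C(F)(F)F; trifluoroacetic acid, OC(=O)C(F)(F)F (the C5 oxygen comes from a trifluoroacetate group, which either can supply)
Why: The C4 carbonyl oxygen should bind the divalent ruthenium centre, and a trifluoroacetate ligand should then remove the C5 proton in a concerted metalation–deprotonation that gives a five-membered ruthenacycle (Ru–O=C4–C4a–C5). The trivalent iodine reagent should oxidise this metallacycle to tetravalent ruthenium, C–O reductive elimination should give the C5 trifluoroacetate 13 and return divalent ruthenium, and aqueous work-up cleaves the labile aryl trifluoroacetate to phenol 14. The closest known reaction type is the ketone-directed ruthenium-catalysed ortho C–H hydroxylation of aryl ketones with a trivalent iodine oxidant in TFA/TFAA, which has been applied to C5 of flavones and chromones. No ring is closed and no stereocentre is formed. The step needs site selectivity and restraint of the oxidant: C5–H is the only C–H bond of ring A and the only one that can reach the carbonyl oxygen through a five-membered ring (C3–H would need a four-membered one, and C2'–H and C6'–H of ring B are out of reach), the pivalate lowers the electron density of ring B, and the new oxygen stays acylated in the anhydride medium until the oxidant is quenched, which should hold back oxidation of the C5/C8 para-dioxygenated ring A to a quinone.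

Step 8
Reactants: 14 5-hydroxy-4'-pivaloyloxy-3',5',6,7,8-pentamethoxyflavone
Product: 15 4'-pivaloyloxy-3',5,5',6,7,8-hexamethoxyflavone
Conditions: Me2SO4 (excess), K2CO3, dry acetone, reflux
Reagents that add atoms: dimethyl sulfate, COS(=O)(=O)OC
Why: Williamson-type O-methylation of the only free hydroxyl should proceed under forcing conditions despite its hydrogen bond to the C4 carbonyl, and anhydrous carbonate in acetone should not cleave the hindered pivalate.

Step 9
Reactants: 15 4'-pivaloyloxy-3',5,5',6,7,8-hexamethoxyflavone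
Product: 16 4'-hydroxy-3',5,5',6,7,8-hexamethoxyflavone
Conditions: NaOMe (1.5 equiv), MeOH/THF, rt; then 1 M HCl
Reagents that add atoms: none
Why: Methoxide transesterification (Zemplén-type) should cleave the aryl ester because the phenoxide is a good leaving group, while the methyl ethers and the pyranone ring are stable to methoxide at room temperature.

Compound list
1 | 2,3,4-trimethoxybenzaldehyde | COc1ccc(C=O)c(OC)c1OC | starting material
2 | 2,3,4-trimethoxyphenyl formate | COc1ccc(OC=O)c(OC)c1OC | intermediate (not isolated)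
3 | 2,3,4-trimethoxyphenol | COc1ccc(O)c(OC)c1OC | intermediate
4 | difluoroboron O,O-chelate of 2'-hydroxy-3',4',5'-trimethoxyacetophenone | CC1=[O+][B-](F)(F)Oc2c(OC)c(OC)c(OC)cc12 | intermediate (not isolated)
5 | 2'-hydroxy-3',4',5'-trimethoxyacetophenone | CC(=O)c1cc(OC)c(OC)c(OC)c1O | intermediate
6 | syringic acid (4-hydroxy-3,5-dimethoxybenzoic acid) | COc1cc(C(=O)O)cc(OC)c1O | starting material
7 | pivaloyl chloride | CC(C)(C)C(=O)Cl | starting material
8 | 3,5-dimethoxy-4-(pivaloyloxy)benzoic pivalic anhydride | COc1cc(C(=O)OC(=O)C(C)(C)C)cc(OC)c1OC(=O)C(C)(C)C | intermediate (not isolated)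
9 | 3,5-dimethoxy-4-(pivaloyloxy)benzoic acid | COc1cc(C(=O)O)cc(OC)c1OC(=O)C(C)(C)C | intermediate
10 | 3,5-dimethoxy-4-(pivaloyloxy)benzoyl chloride | COc1cc(C(=O)Cl)cc(OC)c1OC(=O)C(C)(C)C | intermediate
11 | 1-(2-hydroxy-3,4,5-trimethoxyphenyl)-3-[3,5-dimethoxy-4-(pivaloyloxy)phenyl]propane-1,3-dione | COc1cc(C(=O)CC(=O)c2cc(OC)c(OC)c(OC)c2O)cc(OC)c1OC(=O)C(C)(C)C | intermediate
12 | 4'-pivaloyloxy-3',5',6,7,8-pentamethoxyflavone | COc1cc(-c2cc(=O)c3cc(OC)c(OC)c(OC)c3o2)cc(OC)c1OC(=O)C(C)(C)C | intermediate
13 | 4'-pivaloyloxy-5-trifluoroacetoxy-3',5',6,7,8-pentamethoxyflavone | COc1cc(-c2cc(=O)c3c(OC(=O)C(F)(F)F)c(OC)c(OC)c(OC)c3o2)cc(OC)c1OC(=O)C(C)(C)C | intermediate (not isolated)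
14 | 5-hydroxy-4'-pivaloyloxy-3',5',6,7,8-pentamethoxyflavone | COc1cc(-c2cc(=O)c3c(O)c(OC)c(OC)c(OC)c3o2)cc(OC)c1OC(=O)C(C)(C)C | intermediate
15 | 4'-pivaloyloxy-3',5,5',6,7,8-hexamethoxyflavone | COc1cc(-c2cc(=O)c3c(OC)c(OC)c(OC)c(OC)c3o2)cc(OC)c1OC(=O)C(C)(C)C | intermediate
16 | 4'-hydroxy-3',5,5',6,7,8-hexamethoxyflavone | COc1cc(-c2cc(=O)c3c(OC)c(OC)c(OC)c(OC)c3o2)cc(OC)c1O | target

Total step count: 9. Longest linear sequence: 7 steps (steps 1, 2, 5, 6, 7, 8, 9; the ring B branch through steps 3 and 4 is equally long).

Steps most likely to fail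

Step 7. The trivalent iodine oxidant may attack the electron-rich ring A instead of, or after, the directed C–O bond formation (oxidative demethylation towards a quinone), or the catalyst may turn over poorly next to the C6 methoxy group. The fallback brings the C5 oxygen in before the flavone is built. It sets out from acetophenone 5. Electrophilic bromination at the one free ring position (NBS, MeCN, rt) should give 6'-bromo-2'-hydroxy-3',4',5'-trimethoxyacetophenone F1. Copper-catalysed Ullmann-type methoxylation (NaOMe, CuBr cat., MeOH/DMF, reflux) should then give 2'-hydroxy-3',4',5',6'-tetramethoxyacetophenone F2. Acylation of its dianion with acid chloride 10 under the conditions of step 5 gives 1-(2-hydroxy-3,4,5,6-tetramethoxyphenyl)-3-[3,5-dimethoxy-4-(pivaloyloxy)phenyl]propane-1,3-dione F3. Cyclodehydration as in step 6 comes back to the route at 15, so steps 7 and 8 are no longer needed.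

Step 5. The acid chloride may acylate the phenoxide oxygen instead of the enolate carbon, a second acylation may follow, or the strongly basic medium may cleave or transfer the pivalate. The fallback builds ring C through a chalcone and puts the pivalate on afterwards. It sets out from acetophenone 5. Claisen–Schmidt condensation with bought 4-benzyloxy-3,5-dimethoxybenzaldehyde F4 (KOH, EtOH, rt) should give (E)-1-(2-hydroxy-3,4,5-trimethoxyphenyl)-3-(4-benzyloxy-3,5-dimethoxyphenyl)prop-2-en-1-one F5. Oxidative cyclisation (I2 cat., DMSO, 120 °C) should give 4'-benzyloxy-3',5',6,7,8-pentamethoxyflavone F6. Hydrogenolysis (H2, 10% Pd/C, EtOAc/MeOH) should give 4'-hydroxy-3',5',6,7,8-pentamethoxyflavone F7. Acylation with pivaloyl chloride 7 (pyridine, DMAP cat., CH2Cl2) comes back to the route at 12.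

Step 8. Methylation of the hydrogen-bonded 5-hydroxyl may be slow, and under the long heating it needs the pivalate may be lost, followed by methylation at O4', which would erase the difference between the two oxygens. The fallback changes the protecting group before the methylation. It sets out from 14. Methanolysis (NaOMe, MeOH, rt, under N2; then dilute HCl) should give 4',5-dihydroxy-3',5',6,7,8-pentamethoxyflavone F8. Benzylation of the unchelated phenol alone (BnBr 1 equiv, K2CO3, DMF, rt) should give 4'-benzyloxy-5-hydroxy-3',5',6,7,8-pentamethoxyflavone F9. Forced methylation (Me2SO4, K2CO3, acetone, reflux), which the benzyl ether tolerates, should give 4'-benzyloxy-3',5,5',6,7,8-hexamethoxyflavone F10. Hydrogenolysis (H2, 10% Pd/C, EtOAc) comes back to the route at 16 and replaces step 9.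

Further compounds
F1 | step 7 | 6'-bromo-2'-hydroxy-3',4',5'-trimethoxyacetophenone | CC(=O)c1c(Br)c(OC)c(OC)c(OC)c1O
F2 | step 7 | 2'-hydroxy-3',4',5',6'-tetramethoxyacetophenone | CC(=O)c1c(OC)c(OC)c(OC)c(OC)c1O
F3 | step 7 | 1-(2-hydroxy-3,4,5,6-tetramethoxyphenyl)-3-[3,5-dimethoxy-4-(pivaloyloxy)phenyl]propane-1,3-dione | COc1cc(C(=O)CC(=O)c2c(OC)c(OC)c(OC)c(OC)c2O)cc(OC)c1OC(=O)C(C)(C)C
F4 | step 5 | 4-benzyloxy-3,5-dimethoxybenzaldehyde | COc1cc(C=O)cc(OC)c1OCc1ccccc1
F5 | step 5 | (E)-1-(2-hydroxy-3,4,5-trimethoxyphenyl)-3-(4-benzyloxy-3,5-dimethoxyphenyl)prop-2-en-1-one | COc1cc(/C=C/C(=O)c2cc(OC)c(OC)c(OC)c2O)cc(OC)c1OCc1ccccc1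
F6 | step 5 | 4'-benzyloxy-3',5',6,7,8-pentamethoxyflavone | COc1cc(-c2cc(=O)c3cc(OC)c(OC)c(OC)c3o2)cc(OC)c1OCc1ccccc1
F7 | step 5 | 4'-hydroxy-3',5',6,7,8-pentamethoxyflavone | COc1cc(-c2cc(=O)c3cc(OC)c(OC)c(OC)c3o2)cc(OC)c1O
F8 | step 8 | 4',5-dihydroxy-3',5',6,7,8-pentamethoxyflavone | COc1cc(-c2cc(=O)c3c(O)c(OC)c(OC)c(OC)c3o2)cc(OC)c1O
F9 | step 8 | 4'-benzyloxy-5-hydroxy-3',5',6,7,8-pentamethoxyflavone | COc1cc(-c2cc(=O)c3c(O)c(OC)c(OC)c(OC)c3o2)cc(OC)c1OCc1ccccc1
F10 | step 8 | 4'-benzyloxy-3',5,5',6,7,8-hexamethoxyflavone | COc1cc(-c2cc(=O)c3c(OC)c(OC)c(OC)c(OC)c3o2)cc(OC)c1OCc1ccccc1
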